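Start at the late end: by 140 min the north-east run creeps to 118.1 mM.

all flasks: starting material 200 mM
- south: partner 200 mM
- north-east: partner 200 mM; target 60.0 mM
- east: partner 66.0 mM; time 140 min
- south run (time / min: [target] / mM): 5.0: 7.5; 15: 20.2; 29: 35.1; 46: 48.7; 66: 59.7; 88: 68.8; 110: 74.9; 140: 79.9
- north-east run (time / min: [target] / mM): 5.0: 66.3; 15: 77.3; 29: 90.0; 46: 101.1; 66: 108.7; 88: 114.3; 110: 117.0; 140: 118.1

(standard deviation of a reading: 0.6 mM)
1. target in the east run at 140 min, as a share of the starting material charged
- Overall: starting material + partner -> target.
- Constant volume, constant temperature.
- Bound and free are read together.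
- "The second partner" is partner.

Read a stall quotient Q there, target over starting material times partner: 5.87 M⁻¹. Now bracket the east run. Partner is the limiting reagent, which caps the share at 33.0%.

For a bound from below, stop the east run at Q, which gives 16.3%. Test that brake at one moment. As a brake from target, Q sets the north-east start rate at 0.744 of the south rate, yet by 15 min the north-east run has made 0.856 of the south amount, a reading higher than that ratio. So Q brakes too hard, and this bound stands low.

For a tighter bound from above, define k, the forward constant of the south run, first order in starting material and first order in partner, read at 15 min: 0.0374 M⁻¹ min⁻¹. Run the east flask forward on k with no brake: 19.9%.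

The central value of the forecast, 15.5%, sits below this bracket, while its range, from 13.5% to 17.5%, reaches above the low end. It warns: “The partner order is untested”.

The east run gives 21.4%, above the bracket.

    starting material + partner ⇌ target + by-product (0.07260 M⁻¹ min⁻¹, 0.03774 M⁻¹ min⁻¹)
    2 partner ⇌ idle reagent dimer, settled at all times (4.700 M⁻¹)
    target + partner → side product (0.02244 M⁻¹ min⁻¹)

Solve k from that east share: 0.0430 M⁻¹ min⁻¹, larger than the south k. Partner pairs into idle reagent dimer, and at the start the free share of the charge is 51.0% in the south run against 69.8% in the east run. The simulated run with that joining taken away proves the effect: the apparent order in partner is 0.69 because of it, and 1.0 without it.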